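The naphthalene is cut at C1–C8a. With the 4-hydroxyphenyl group on C1, the aroyl groups on C2 and C3, a hydrogen on C4 and the diol on ring A (C4a–C8a), C2 and C3 are the α-carbons of a 1,4-diaryl-1,4-diketone and C1 and C4 the methine carbons of two arylidene groups, the one at C4 bringing ring A. A single acid-promoted Friedel–Crafts closure of this (E,E)-dienedione, built as its heptamethyl ether from a symmetrical diketone and two aldehydes, joins the ring A carbon para to a methoxy group to the enone carbon C1 and delivers ring B as a trans-1,2-dihydronaphthalene. Dehydrogenation and sevenfold demethylation follow.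

Key step: step 4

Remark: the target has no stereocentre, so the two centres formed in step 4 are racemic and vanish in step 5. All seven phenols are carried as methyl ethers; locants C1–C8a in steps 4 and 5 are the naphthalene locants defined above.

Step 1
Reactants: 1 1,3-dimethoxybenzene; 2 succinyl chloride
Product: 3 1,4-bis(2,4-dimethoxyphenyl)butane-1,4-dione
Conditions: AlCl3 (2.4 equiv), 1 (2.2 equiv), CH2Cl2, 0 °C; ice/aq. HCl
Reagents that add atoms: none
Why: Friedel–Crafts acylation, in which each acyl chloride end attacks one arene at the carbon para to one methoxy group and ortho to the other, each new ketone deactivates its own ring so that one diacid chloride joins exactly two arenes, and 0 °C should keep the ortho-methoxy groups from Lewis-acid cleavage.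

Step 2
Reactants: 3 1,4-bis(2,4-dimethoxyphenyl)butane-1,4-dione; 4 3,4-dimethoxybenzaldehyde
Product: 7 (2E)-2-(3,4-dimethoxybenzylidene)-1,4-bis(2,4-dimethoxyphenyl)butane-1,4-dione, via aldol adduct 5 (not isolated), via mesylate 6 (not isolated)
Conditions: LiN(SiMe3)2 (1.0 equiv), THF, −78 °C; 4, −78 °C; AcOH, −78 °C; crude: MsCl, Et3N, CH2Cl2, 0 °C; DBU, 0 °C to rt
Reagents that add atoms: none
Why: Directed crossed aldol addition followed by mesylation and E1cB elimination, in which one equivalent of amide base forms only the mono-enolate, the cold-quenched adduct 5 cannot take up a second aldehyde (a base-catalysed condensation is not expected to stop here, because the methylene of 7 should be more acidic than that of 3), and loss of methanesulfonate gives the more stable E alkene with ring A trans to the aroyl group.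

Step 3
Reactants: 7 (2E)-2-(3,4-dimethoxybenzylidene)-1,4-bis(2,4-dimethoxyphenyl)butane-1,4-dione; 8 4-methoxybenzaldehyde
Product: 11 (2E,3E)-2-(3,4-dimethoxybenzylidene)-3-(4-methoxybenzylidene)-1,4-bis(2,4-dimethoxyphenyl)butane-1,4-dione, via aldol adduct 9 (not isolated), via mesylate 10 (not isolated)
Conditions: LiN(SiMe3)2 (1.05 equiv), THF, −78 °C; 8, −78 °C; AcOH, −78 °C; crude: MsCl, Et3N, CH2Cl2, 0 °C; DBU, 0 °C to rt
Reagents that add atoms: none
Why: The same directed aldol–mesylation–E1cB sequence applies, since the remaining methylene is the only acidic site of 7, its cross-conjugated dienolate should add to the aldehyde through the α-carbon under kinetic control, and elimination from 10 gives the E alkene, any Z isomer being harmless because the acid of step 4 equilibrates both alkene geometries.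

Step 4
Reactants: 11 (2E,3E)-2-(3,4-dimethoxybenzylidene)-3-(4-methoxybenzylidene)-1,4-bis(2,4-dimethoxyphenyl)butane-1,4-dione
Product: 13 rac-[(1R,2S)-6,7-dimethoxy-1-(4-methoxyphenyl)-1,2-dihydronaphthalene-2,3-diyl]bis[(2,4-dimethoxyphenyl)methanone], via enol 12 (not isolated)
Conditions: CF3SO3H (3 equiv), CH2Cl2, 0 °C to rt; aq. NaHCO3
Reagents that add atoms: none
Why: CF3SO3H protonates the oxygen of the C2 aroyl group and turns C1=C2 into a hydroxyallyl cation whose C1 end is a 4-methoxybenzylic carbon; C8a of ring A, held next to C1 because ring A is cis to C2 across the E C3=C4 bond, attacks C1, proton loss re-aromatises ring A to give enol 12, and ketonisation gives 13. The closest known reaction type is the triflic-acid cyclisation of (E,E)-dibenzylidenesuccinates to trans-1-aryl-1,2-dihydronaphthalenes, an intramolecular Friedel–Crafts conjugate alkylation. Ring B closes in the 6-endo-trig mode, because both carbons of the attacked C1=C2 bond end up inside the new ring. C1 forms without facial bias and is racemic, while C2 is set when 12 is protonated and stays epimerisable in acid, so the trans isomer should result under thermodynamic control; both centres are erased in step 5. The step needs ring A, and not the anisyl ring or an aroyl ring, as the nucleophile: the attacking carbon of ring A is para to a methoxy group, the anisyl carbon that could attack C4 is meta to its methoxy group, the ring A carbon between the side chain and the neighbouring methoxy group is flanked on both sides, and the free ortho carbon of each aroyl ring is meta to both of its methoxy groups, which shuts off a Nazarov-type closure. Capping every phenol, including the two ortho to the carbonyl groups, prevents oxa-Michael closure to flavanone-type rings.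

Step 5
Reactants: 13 rac-[(1R,2S)-6,7-dimethoxy-1-(4-methoxyphenyl)-1,2-dihydronaphthalene-2,3-diyl]bis[(2,4-dimethoxyphenyl)methanone]
Product: 14 [6,7-dimethoxy-1-(4-methoxyphenyl)naphthalene-2,3-diyl]bis[(2,4-dimethoxyphenyl)methanone]
Conditions: DDQ (1.5 equiv), toluene, 80 °C
Reagents that add atoms: none
Why: Quinone dehydrogenation, in which DDQ abstracts hydride from the doubly benzylic C1–H (the cation is stabilised by the 4-methoxyphenyl group and by the C6 methoxy group para to C8a) and loss of the acidic C2 proton gives the naphthalene, so both stereocentres disappear and aromatisation drives the reaction.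

Step 6
Reactants: 14 [6,7-dimethoxy-1-(4-methoxyphenyl)naphthalene-2,3-diyl]bis[(2,4-dimethoxyphenyl)methanone]
Product: 15 [6,7-dihydroxy-1-(4-hydroxyphenyl)naphthalene-2,3-diyl]bis[(2,4-dihydroxyphenyl)methanone]
Conditions: BBr3 (14 equiv), CH2Cl2, −78 °C to rt; H2O, 0 °C
Reagents that add atoms: none
Why: Lewis-acid ether cleavage (BBr3 demethylation), in which each methoxy oxygen binds boron and bromide removes the methyl group by SN2 displacement, the two methoxy groups ortho to the carbonyl groups going first through chelation and the other five with excess reagent, while the diaryl ketones and the biaryl bond are inert and water hydrolyses the aryl borates to the seven phenols.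

Compound list
1 | 1,3-dimethoxybenzene | COc1cccc(OC)c1 | starting material
2 | succinyl chloride (butanedioyl dichloride) | ClC(=O)CCC(Cl)=O | starting material
3 | 1,4-bis(2,4-dimethoxyphenyl)butane-1,4-dione | COc1ccc(c(OC)c1)C(=O)CCC(=O)c1ccc(OC)cc1OC | intermediate
4 | 3,4-dimethoxybenzaldehyde | COc1ccc(C=O)cc1OC | starting material
5 | 2-[(3,4-dimethoxyphenyl)(hydroxy)methyl]-1,4-bis(2,4-dimethoxyphenyl)butane-1,4-dione (aldol adduct; racemic, both diastereomers, centres left open because both are destroyed in step 2) | COc1ccc(cc1OC)C(O)C(CC(=O)c1ccc(OC)cc1OC)C(=O)c1ccc(OC)cc1OC | intermediate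
6 | 2-[(3,4-dimethoxyphenyl)(methanesulfonyloxy)methyl]-1,4-bis(2,4-dimethoxyphenyl)butane-1,4-dione (mesylate of 5; racemic, both diastereomers) | COc1ccc(cc1OC)C(OS(C)(=O)=O)C(CC(=O)c1ccc(OC)cc1OC)C(=O)c1ccc(OC)cc1OC | intermediate
7 | (2E)-2-(3,4-dimethoxybenzylidene)-1,4-bis(2,4-dimethoxyphenyl)butane-1,4-dione | COc1ccc(cc1OC)/C=C(\CC(=O)c1ccc(OC)cc1OC)C(=O)c1ccc(OC)cc1OC | intermediate
8 | 4-methoxybenzaldehyde | COc1ccc(C=O)cc1 | starting material
9 | (2E)-2-(3,4-dimethoxybenzylidene)-3-[hydroxy(4-methoxyphenyl)methyl]-1,4-bis(2,4-dimethoxyphenyl)butane-1,4-dione (aldol adduct; racemic, both diastereomers, sp3 centres left open) | COc1ccc(cc1)C(O)C(C(=O)c1ccc(OC)cc1OC)/C(=C\c1ccc(OC)c(OC)c1)C(=O)c1ccc(OC)cc1OC | intermediate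
10 | (2E)-2-(3,4-dimethoxybenzylidene)-3-[(methanesulfonyloxy)(4-methoxyphenyl)methyl]-1,4-bis(2,4-dimethoxyphenyl)butane-1,4-dione (mesylate of 9; racemic, both diastereomers) | COc1ccc(cc1)C(OS(C)(=O)=O)C(C(=O)c1ccc(OC)cc1OC)/C(=C\c1ccc(OC)c(OC)c1)C(=O)c1ccc(OC)cc1OC | intermediate
11 | (2E,3E)-2-(3,4-dimethoxybenzylidene)-3-(4-methoxybenzylidene)-1,4-bis(2,4-dimethoxyphenyl)butane-1,4-dione | COc1ccc(cc1)/C=C(/C(=O)c1ccc(OC)cc1OC)\C(=C/c1ccc(OC)c(OC)c1)C(=O)c1ccc(OC)cc1OC | intermediate
12 | (2,4-dimethoxyphenyl){3-[(2,4-dimethoxyphenyl)(hydroxy)methylidene]-6,7-dimethoxy-4-(4-methoxyphenyl)-3,4-dihydronaphthalen-2-yl}methanone (enol; racemic, enol geometry not defined) | COc1ccc(cc1)C1C(=C(O)c2ccc(OC)cc2OC)C(C(=O)c2ccc(OC)cc2OC)=Cc2cc(OC)c(OC)cc12 | intermediate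
13 | rac-[(1R,2S)-6,7-dimethoxy-1-(4-methoxyphenyl)-1,2-dihydronaphthalene-2,3-diyl]bis[(2,4-dimethoxyphenyl)methanone] (trans; one enantiomer drawn) | COc1ccc(cc1)[C@H]1[C@H](C(=O)c2ccc(OC)cc2OC)C(C(=O)c2ccc(OC)cc2OC)=Cc2cc(OC)c(OC)cc21 | intermediate
14 | [6,7-dimethoxy-1-(4-methoxyphenyl)naphthalene-2,3-diyl]bis[(2,4-dimethoxyphenyl)methanone] | COc1ccc(cc1)-c1c(C(=O)c2ccc(OC)cc2OC)c(C(=O)c2ccc(OC)cc2OC)cc2cc(OC)c(OC)cc12 | intermediate
15 | [6,7-dihydroxy-1-(4-hydroxyphenyl)naphthalene-2,3-diyl]bis[(2,4-dihydroxyphenyl)methanone] (CNP0304576.0; no stereocentre) | O=C(c1ccc(O)cc1O)c1cc2cc(O)c(O)cc2c(-c2ccc(O)cc2)c1C(=O)c1ccc(O)cc1O | target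

Total step count: 6. Longest linear sequence: 6 steps (1 → 3 → 7 → 11 → 13 → 14 → 15).

Steps most likely to fail

Step 4. Capture of the cation by ring A may be too slow, because the hydroxyallyl cation is stabilised by two donor-substituted aryl groups, or multiple protonation of the carbonyl and methoxy groups may deactivate ring A. Only alkene isomerisation and slow degradation would then be seen; closure through the anisyl ring is a lesser risk. The fallback generates the C1 cation from an alcohol instead of an enone. It sets out from hydroxy ketone 9, which is isolated after the cold quench of step 3 and treated with BF3·OEt2 in CH2Cl2 at −20 to 0 °C. Ionisation of the 4-methoxybenzylic alcohol and Friedel–Crafts cycloalkylation by the same ring A carbon should form C1–C8a directly, the epimerisable C2 settling to the trans ketone, so the route is rejoined at 13. This benzylic-cation cycloalkylation is the standard closure of aryltetralin-type rings and makes no new compound.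

Step 3. Retro-aldol reversal of the hindered aldolate on the way to the quench, or attack of the cross-conjugated dienolate through its γ-carbon, may erode the addition. The fallback replaces the kinetic addition–activation–elimination sequence by a single condensation under thermodynamic control. It sets out from 7 and 8, which are heated with piperidinium acetate in toluene with azeotropic removal of water, the way deoxybenzoins, which have a comparably acidic methylene, are condensed with aryl aldehydes to α-aryl chalcones. Iminium activation of the aldehyde and irreversible dehydration should pull the reversible C–C bond formation through, and the route is rejoined at 11. No new compound is made.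

Step 2. Proton exchange between enolate and adduct, or incomplete mono-enolisation, may lead to double addition, and the adduct may cleave by retro-aldol reaction during mesylation. The fallback is a Wittig olefination that can deliver only one arylidene group. It sets out from 1, which is acylated with fumaryl chloride (AlCl3, CH2Cl2, 0 °C) to give the enedione (2E)-1,4-bis(2,4-dimethoxyphenyl)but-2-ene-1,4-dione F1. Conjugate addition of PBu3 and a proton shift should give the stabilised ylide 2-(tributyl-λ5-phosphanylidene)-1,4-bis(2,4-dimethoxyphenyl)butane-1,4-dione F2, which olefinates 4 in THF at rt to 60 °C with the E alkene favoured, and the route is rejoined at 7. This is the phospha-Michael/Wittig sequence known for fumarates, maleates and maleimides.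

Further compounds
F0 | step 4 | none | none
F0 | step 3 | none | none
F1 | step 2 | (2E)-1,4-bis(2,4-dimethoxyphenyl)but-2-ene-1,4-dione | COc1ccc(c(OC)c1)C(=O)/C=C/C(=O)c1ccc(OC)cc1OC
F2 | step 2 | 2-(tributyl-λ5-phosphanylidene)-1,4-bis(2,4-dimethoxyphenyl)butane-1,4-dione | CCCCP(CCCC)(CCCC)=C(CC(=O)c1ccc(OC)cc1OC)C(=O)c1ccc(OC)cc1OC
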